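**Retrosynthetic overview**
- The coumarin lactone ring is made last, by Knoevenagel condensation and lactonisation of a quinone methide (masked salicylaldehyde, fragment 1) with a methyl pyranone-acetate (fragment 2); this forms C3–C4 and the lactone C–O.
- Fragment 2: the dihydropyranone ring (first ring made) closes under acid from an open C8 chain that carries C4' as a dithiane and C6' as a methyl enol ether.
- Key disconnection: C3'–C4' and C4'–C5' are both cut at C4'. C4' is used as a doubly nucleophilic carbonyl carbon (silyl dithiane) that joins two electrophiles, (S)-propylene oxide and methyl 4-bromo-3-methoxycrotonate, in one pot.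
- Fragment 1: the isochromene quinone methide (second ring, temporary) comes from orthoformate closure of a resorcinol triol; the side chain comes from an aryl Grignard reagent and (2R,3R)-2,3-epoxybutane, which sets both side-chain stereocentres at once.
- Ring order: dihydropyranone, then temporary isochromene, then coumarin.

Assumption: the target is taken exactly as drawn, (2R,3R) in the hydroxybutyl side chain and (S) at the pyranone methyl carbon; pyranone atoms are called O1', C2' (bears CH3), C3', C4' (C=O), C5', C6' (bonded to coumarin C3); compounds 1, 2, 3, 11 and 13 are bought.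

**Step 1**
Reactants: 1 2-(tert-butyldimethylsilyl)-1,3-dithiane; 2 (2S)-2-methyloxirane; 3 methyl (2E)-4-bromo-3-methoxybut-2-enoate
Product: 7 methyl (2E)-4-{2-[(2S)-2-(tert-butyldimethylsilyloxy)propyl]-1,3-dithian-2-yl}-3-methoxybut-2-enoate, via lithiated silyl dithiane 4 (not isolated), via lithium alkoxide 5 (not isolated), via silyl-migrated dithiane anion 6 (not isolated)
Conditions: t-BuLi (1.05 equiv), Et2O, −78 → −45 °C; 2, −78 → −25 °C; then 3, HMPA/THF, −78 → 0 °C
Reagents that add atoms: none
Why: Three-component dithiane linchpin coupling (Corey–Seebach umpolung with anion relay): the silyl dithiane anion opens the epoxide at its CH2 so the S carbinol of 2 is carried over untouched, HMPA triggers the 1,4-Brook shift of silicon from carbon to oxygen, and the regenerated dithiane anion displaces the allylic bromide of 3 by SN2, so the future carbonyl carbon C4' acts twice as a nucleophile and links two electrophilic carbons.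

**Step 2**
Reactants: 7 methyl (2E)-4-{2-[(2S)-2-(tert-butyldimethylsilyloxy)propyl]-1,3-dithian-2-yl}-3-methoxybut-2-enoate
Product: 10 methyl [(2S)-2-methyl-4-oxo-3,4-dihydro-2H-pyran-6-yl]acetate, via keto enol ether 8 (not isolated), via hydroxy ketone 9 (not isolated)
Conditions: PhI(OCOCF3)2 (1.5 equiv), MeCN/H2O (9:1), 0 °C; then 2 M aq. HCl, rt
Reagents that add atoms: water, O
Why: Oxidative dithioacetal hydrolysis by trivalent iodine frees the C4' ketone, acid then removes the silyl ether, and the freed hydroxyl adds to the enol-ether carbon C6' (oxa-conjugate addition/ketalisation) with loss of methanol toward the ketone to give the vinylogous ester, the C2' centre being untouched and staying S.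

**Step 3**
Reactants: 11 2-bromo-4,6-dimethoxybenzaldehyde
Product: 12 1-bromo-3,5-dimethoxy-2-methylbenzene
Conditions: Et3SiH (3 equiv), TFA, CH2Cl2, 0 °C → rt
Reagents that add atoms: none
Why: Ionic hydrogenation: the protonated electron-rich aldehyde takes hydride from the silane, the benzylic oxygen ionises to a cation stabilised by the ortho and para methoxy groups, and a second hydride gives the methyl group while the aryl bromide is untouched.

**Step 4**
Reactants: 12 1-bromo-3,5-dimethoxy-2-methylbenzene; 13 (2R,3R)-2,3-dimethyloxirane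
Product: 15 (2R,3R)-3-(3,5-dimethoxy-2-methylphenyl)butan-2-ol, via aryl Grignard reagent 14 (not isolated)
Conditions: Mg, THF, 50 °C; then CuBr·SMe2 (10 mol%), 13 (0.7 equiv), THF, −30 °C → rt; H2O
Reagents that add atoms: none
Why: Copper-catalysed Grignard opening of the C2-symmetric trans epoxide (both carbons equivalent) by SN2 with inversion, so the (2R,3R) epoxide gives the (2R,3R) alcohol in one step: the carbinol carbon is untouched and stays R, and the attacked carbon is inverted but is again R because aryl now ranks below the carbinol carbon.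

**Step 5**
Reactants: 15 (2R,3R)-3-(3,5-dimethoxy-2-methylphenyl)butan-2-ol
Product: 16 (2R,3R)-3-(3,5-dihydroxy-2-methylphenyl)butan-2-ol
Conditions: BBr3 (4 equiv), CH2Cl2, −78 → 0 °C; then H2O
Reagents that add atoms: none
Why: Lewis-acid cleavage of aryl methyl ethers (bromide attacks the O-methyl of the boron-complexed ether) while the secondary alcohol is held as a borate at low temperature and returns on hydrolysis, so both stereocentres are kept.

**Step 6**
Reactants: 16 (2R,3R)-3-(3,5-dihydroxy-2-methylphenyl)butan-2-ol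
Product: 18 (3R,4R)-8-hydroxy-3,4,5-trimethyl-4,6-dihydro-3H-isochromen-6-one, via ethoxy acetal 17 (not isolated)
Conditions: HC(OEt)3 (3 equiv), TFA (1 equiv), CH2Cl2, 0 °C → rt; concentrate
Reagents that add atoms: triethyl orthoformate, CCOC(OCC)OCC
Why: Tethered formylation of oxa-Pictet–Spengler type: the side-chain alcohol exchanges into the orthoester, the derived oxocarbenium ion attacks the only free ortho position (para to one phenol, ortho to the other) in a six-membered closure, and loss of the last ethanol gives the vinylogous-ester quinone methide, an aldehyde equivalent, with no stereocentre touched.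

**Step 7**
Reactants: 18 (3R,4R)-8-hydroxy-3,4,5-trimethyl-4,6-dihydro-3H-isochromen-6-one; 10 methyl [(2S)-2-methyl-4-oxo-3,4-dihydro-2H-pyran-6-yl]acetate
Product: 21 7-hydroxy-5-[(2R,3R)-3-hydroxybutan-2-yl]-6-methyl-3-[(2S)-2-methyl-4-oxo-3,4-dihydro-2H-pyran-6-yl]-2H-chromen-2-one, via isochroman adduct 19 (not isolated), via arylidene ester 20 (not isolated)
Conditions: piperidine (20 mol%), AcOH (20 mol%), EtOH, 60 °C
Reagents that add atoms: none
Why: Knoevenagel condensation of a salicylaldehyde equivalent: the dienolate of 10 (CH2 flanked by the ester and the vinylogous ketone) adds to the methide carbon of 18, E1cB opening of the isochroman frees the side-chain alcohol and gives the arylidene ester, and the ortho phenol closes the lactone with loss of methanol to the aromatic coumarin, with no stereocentre made or touched.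

**Compound list**
1 | 2-(tert-butyldimethylsilyl)-1,3-dithiane | CC(C)(C)[Si](C)(C)C1SCCCS1 | starting material
2 | (2S)-2-methyloxirane | C[C@H]1CO1 | starting material
3 | methyl (2E)-4-bromo-3-methoxybut-2-enoate | COC(=O)/C=C(/OC)CBr | starting material
4 | 2-lithio-2-(tert-butyldimethylsilyl)-1,3-dithiane | [Li]C1([Si](C)(C)C(C)(C)C)SCCCS1 | intermediate
5 | lithium (2S)-1-[2-(tert-butyldimethylsilyl)-1,3-dithian-2-yl]propan-2-olate | C[C@@H](CC1([Si](C)(C)C(C)(C)C)SCCCS1)O[Li] | intermediate
6 | 2-lithio-2-[(2S)-2-(tert-butyldimethylsilyloxy)propyl]-1,3-dithiane | C[C@@H](CC1([Li])SCCCS1)O[Si](C)(C)C(C)(C)C | intermediate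
7 | methyl (2E)-4-{2-[(2S)-2-(tert-butyldimethylsilyloxy)propyl]-1,3-dithian-2-yl}-3-methoxybut-2-enoate | COC(=O)/C=C(/OC)CC1(C[C@H](C)O[Si](C)(C)C(C)(C)C)SCCCS1 | intermediate
8 | methyl (2E,7S)-7-(tert-butyldimethylsilyloxy)-3-methoxy-5-oxooct-2-enoate | COC(=O)/C=C(/OC)CC(=O)C[C@H](C)O[Si](C)(C)C(C)(C)C | intermediate
9 | methyl (2E,7S)-7-hydroxy-3-methoxy-5-oxooct-2-enoate | COC(=O)/C=C(/OC)CC(=O)C[C@H](C)O | intermediate
10 | methyl [(2S)-2-methyl-4-oxo-3,4-dihydro-2H-pyran-6-yl]acetate | COC(=O)CC1=CC(=O)C[C@H](C)O1 | intermediate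
11 | 2-bromo-4,6-dimethoxybenzaldehyde | COc1cc(OC)c(C=O)c(Br)c1 | starting material
12 | 1-bromo-3,5-dimethoxy-2-methylbenzene | COc1cc(OC)c(C)c(Br)c1 | intermediate
13 | (2R,3R)-2,3-dimethyloxirane | C[C@H]1O[C@@H]1C | starting material
14 | (3,5-dimethoxy-2-methylphenyl)magnesium bromide | COc1cc(OC)c(C)c([Mg]Br)c1 | intermediate
15 | (2R,3R)-3-(3,5-dimethoxy-2-methylphenyl)butan-2-ol | COc1cc(OC)c(C)c(c1)[C@@H](C)[C@@H](C)O | intermediate
16 | (2R,3R)-3-(3,5-dihydroxy-2-methylphenyl)butan-2-ol | Cc1c(O)cc(O)cc1[C@@H](C)[C@@H](C)O | intermediate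
17 | (3R,4R)-1-ethoxy-3,4,5-trimethyl-3,4-dihydro-1H-isochromene-6,8-diol (C1 epimers) | CCOC1O[C@H](C)[C@H](C)c2c(C)c(O)cc(O)c21 | intermediate
18 | (3R,4R)-8-hydroxy-3,4,5-trimethyl-4,6-dihydro-3H-isochromen-6-one | CC1=C2[C@@H](C)[C@@H](C)OC=C2C(O)=CC1=O | intermediate
19 | methyl 2-[(3R,4R)-6,8-dihydroxy-3,4,5-trimethyl-3,4-dihydro-1H-isochromen-1-yl]-2-[(2S)-2-methyl-4-oxo-3,4-dihydro-2H-pyran-6-yl]acetate (epimers at C1 and the acetate carbon) | COC(=O)C(C1O[C@H](C)[C@H](C)c2c(C)c(O)cc(O)c21)C1=CC(=O)C[C@H](C)O1 | intermediate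
20 | methyl 3-{2,4-dihydroxy-6-[(2R,3R)-3-hydroxybutan-2-yl]-5-methylphenyl}-2-[(2S)-2-methyl-4-oxo-3,4-dihydro-2H-pyran-6-yl]prop-2-enoate (alkene geometry not fixed) | COC(=O)C(=Cc1c(O)cc(O)c(C)c1[C@@H](C)[C@@H](C)O)C1=CC(=O)C[C@H](C)O1 | intermediate
21 | 7-hydroxy-5-[(2R,3R)-3-hydroxybutan-2-yl]-6-methyl-3-[(2S)-2-methyl-4-oxo-3,4-dihydro-2H-pyran-6-yl]-2H-chromen-2-one | Cc1c(O)cc2oc(=O)c(C3=CC(=O)C[C@H](C)O3)cc2c1[C@@H](C)[C@@H](C)O | target

**Totals**
Total steps: 7. Longest linear sequence: 5 steps (11 → 21, steps 3 to 7); fragment 2 takes 2 steps (steps 1 and 2).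

**Three steps most likely to fail**

Step 1. Anion 6 is a hindered, strongly basic carbanion, and 3 carries an ester and acidic allylic protons, so proton transfer or attack at the ester may outrun the SN2 alkylation. The fallback sets out from anion 6 and comes back at 10. It keeps the dithiane/epoxide bond but makes the C4'–C5' bond by an aldol reaction. Quench 6 with NH4Cl to give 2-[(2S)-2-(tert-butyldimethylsilyloxy)propyl]-1,3-dithiane F1. Hydrolyse it with PhI(OCOCF3)2 in aqueous MeCN to (3S)-3-(tert-butyldimethylsilyloxy)butanal F2. Add the dianion of methyl acetoacetate (NaH then n-BuLi, THF, −78 °C) to obtain methyl (7S)-7-(tert-butyldimethylsilyloxy)-5-hydroxy-3-oxooctanoate F3. Oxidise the new carbinol with Dess–Martin periodinane to methyl (7S)-7-(tert-butyldimethylsilyloxy)-3,5-dioxooctanoate F4. Treat this with aqueous HCl in MeCN, which removes the silyl group and cyclodehydrates to 10.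

Step 6. Formylation could also go between the two phenols, and the quinone methide can lose its formyl carbon again in acid. The fallback sets out from 15 and comes back at 18, and it also replaces step 5. Formylate the dimethyl ether first with Cl2CHOMe and TiCl4 in CH2Cl2 at −78 → 0 °C. The position between the two methoxy groups is shielded, so attack goes next to the side chain and the aldehyde closes onto the side-chain hydroxyl, giving (3R,4R)-6,8-dimethoxy-3,4,5-trimethyl-3,4-dihydro-1H-isochromen-1-ol F6. Cleave both ethers with BBr3; the lactol then loses water to give 18.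

Step 7. Piperidine can add to the dihydropyranone and open it, the methylene of 10 may be too weakly acidic for clean amine catalysis, and C2' could erode by retro-oxa-Michael opening. The fallback sets out from 10 and comes back at 19, without any amine. Silylate 10 with TBSOTf and Et3N in CH2Cl2 to methyl 2-[(6S)-4-(tert-butyldimethylsilyloxy)-6-methyl-5,6-dihydro-2H-pyran-2-ylidene]acetate F5. Add F5 to quinone methide 18 with Sc(OTf)3 (5 mol%) in CH2Cl2 at −40 °C (vinylogous Mukaiyama–Michael addition at the exocyclic carbon); work-up gives adduct 19, now isolated. DBU (20 mol%) in toluene at 60 °C then opens the isochroman and closes the lactone to 21.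

**Further compounds**
F1 | step 1 | 2-[(2S)-2-(tert-butyldimethylsilyloxy)propyl]-1,3-dithiane | C[C@@H](CC1SCCCS1)O[Si](C)(C)C(C)(C)C
F2 | step 1 | (3S)-3-(tert-butyldimethylsilyloxy)butanal | C[C@@H](CC=O)O[Si](C)(C)C(C)(C)C
F3 | step 1 | methyl (7S)-7-(tert-butyldimethylsilyloxy)-5-hydroxy-3-oxooctanoate (C5 epimers) | COC(=O)CC(=O)CC(O)C[C@H](C)O[Si](C)(C)C(C)(C)C
F4 | step 1 | methyl (7S)-7-(tert-butyldimethylsilyloxy)-3,5-dioxooctanoate | COC(=O)CC(=O)CC(=O)C[C@H](C)O[Si](C)(C)C(C)(C)C
F5 | step 7 | methyl 2-[(6S)-4-(tert-butyldimethylsilyloxy)-6-methyl-5,6-dihydro-2H-pyran-2-ylidene]acetate | COC(=O)C=C1C=C(O[Si](C)(C)C(C)(C)C)C[C@H](C)O1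
F6 | step 6 | (3R,4R)-6,8-dimethoxy-3,4,5-trimethyl-3,4-dihydro-1H-isochromen-1-ol (C1 epimers) | COc1cc(OC)c2C(O)O[C@H](C)[C@H](C)c2c1C
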